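## Structural features

The target is a 3-hydroxyisoflavanone: a chroman-4-one in which the benzo ring A (C4a–C8a) carries hydroxyls at C5 and C7, and ring C (O1, C2, C3, C4, C4a, C8a) carries at C3 a tertiary hydroxyl and ring B. Ring B is a 2,4-dimethoxyphenyl group with a prenyl chain at C3', between the two methoxy groups; it is abbreviated Ar = 2,4-dimethoxy-3-(3-methylbut-2-en-1-yl)phenyl. C3 is the only stereocentre, is R, and is fully substituted (OH, C4 carbonyl, C2 methylene, C1'), so it has no stereogenic neighbour and cannot be corrected by epimerisation. Fragile elements are the trisubstituted prenyl alkene (acid, electrophilic oxidants, hydrogenation), the tertiary benzylic α-ketol (α-ketol shift, base-induced ring opening), the electron-rich ring B and the free acylphloroglucinol phenols. The real difficulty is to make the oxygenated quaternary C3 as one enantiomer and to join it to a 1,3,5-trioxygenated ring A without harming the prenyl group. The key step exploits the alternating pattern of ring A: C5, C7 and C8a carry oxygen and C4a carries the C4 acyl carbon, so the pairs C4a–C5, C6–C7 and C8–C8a are each the two carbons of an oxygen- or acyl-substituted alkyne. The first and third pairs are already linked by the O1–C2–C3–C4 atoms of ring C, and C3 lies in that tether, so it can be set beforehand and is not touched when rings A and C form.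

## Logic of the disconnections

28 ⇒ 27. The two aryl O–C(tert-butyl) bonds at O5 and O7 and the O–Si bond at O3 are cut. The phenols and the α-ketol hydroxyl cannot be carried through organolithium chemistry, and all three groups fall in one acidic operation; the tert-butyl groups arrive with the alkyne building block. Nothing skeletal is gained, but three acidic protons disappear. The forward step must cleave the ethers faster than the prenyl alkene is protonated.

27 ⇒ 26 + 21. C4a–C8a, C5–C6 and C7–C8 are cut, opening rings A and C together. The cut is placed here because each pair of ring A carbons then becomes an alkyne with oxygen or acyl in the right place, and the chain O1–C2–C3–C4 makes two of the three alkynes one molecule. This is the largest simplification of the route: a bicyclic aromatic ketone becomes an acyclic diyne with one stereocentre plus a two-carbon alkyne. The forward step must couple the tethered pair before either alkyne homotrimerises, and must orient 21 with its oxygen on C7, at room temperature.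

26 ⇒ 25 ⇒ 16 + 21. After adjusting the ketone to the alcohol level, the C4–C4a bond (carbonyl carbon to alkyne carbon) is cut, and the terminal ethynyl ether is traced back to the two C–Cl bonds of a dichlorovinyl ether. This removes the second alkyne as the same building block 21 and keeps both acid-sensitive ynol ethers out of the route until its last stages. The forward steps need a non-enolisable aldehyde, organolithium operations at low temperature and a neutral oxidant.

21 ⇒ 19 ⇒ 17. The second π bond of the alkyne is traced back to a vinylic C–Br and a vinylic C–H bond (an elimination in the forward sense), and the C–Br bond is then cut to leave an enol ether. The building block, needed in the largest molar amount of the whole route, thus comes from a commercial liquid in two operations, and the in-flask formation of 12 stays confined to the one occasion where it is unavoidable (13 ⇒ 10 + 11). The forward steps demand a cold, base-buffered passage through the α-bromo ether and cold handling of 21, which loses 2-methylpropene on warming.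

16 ⇒ 15 ⇒ 14 ⇒ 13. No C–C bond is cut: the aldehyde goes back to a primary silyl ether, the two silyl ethers to a diol, and the diol to an epoxide by forming a C–O bond at the methylene carbon. This is where the two CH2O arms on C3 are told apart, one already a vinyl ether and the other an epoxide carbon. The forward opening must be a pure SN2 attack at the methylene so that the C3–O bond, and with it the configuration, is kept.

13 ⇒ 10 + 11. The O–C(vinyl) bond is cut. Installing the masked ethynyl ether on the only free hydroxyl before the epoxide is opened fixes which arm becomes C2 and which becomes C4. The forward step must run under alkoxide conditions only.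

10 ⇒ 9. The two C–O bonds of the oxirane are cut, which removes the only stereocentre and leaves an achiral 2-arylallyl alcohol. The allylic hydroxyl is the handle for a reagent-controlled, hydroxyl-directed epoxidation that ignores the prenyl alkene. The forward step needs high face selectivity and must not open the electron-rich benzylic epoxide.

9 ⇒ 5 + 6. The C1'–C(sp2) bond is cut, giving an aryl metal and a vinyl bromide for a convergent cross-coupling. The forward step needs metalation at C1' only.

5 ⇒ 4 ⇒ 1 + 2. The C–Br bond and the C3'–CH2 bond are cut. The position between the two methoxy groups is the most acidic, and after alkylation the two remaining activated positions are equivalent. The forward bromination must take the arene faster than the alkene.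

## Other disconnections considered

Alternative 1: The cut runs through ring B at C1'–C2' and C5'–C6'. Forward, the diene A1 (1,3-dimethoxy-2-prenyl-1-(trimethylsilyloxy)buta-1,3-diene) would add to the ethynyl ketone A2 (1-(tert-butyldimethylsilyloxy)but-3-yn-2-one) in a [4+2] cycloaddition, and loss of methanol would aromatise the adduct to A3 (2-(tert-butyldimethylsilyloxy)-1-(2-hydroxy-4-methoxy-3-prenylphenyl)ethanone).
- In its favour: the polarity of the two partners fixes the substitution pattern, the prenyl group is placed between the two oxygens without aromatic substitution or metalation, and the reaction type is well known.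
- Against it here: the ring B pattern is reached in two steps from a commercial arene (steps 1 and 2). A1 needs about three steps from a β-keto ester, is hindered at C2 and is labile to hydrolysis. A3 still needs O-methylation, methylenation and desilylation before it meets the chosen route at 9.
- Comparison: structurally it builds the one ring that poses no problem and leaves C3 and rings A and C untouched. Mechanistically it is better precedented than the chosen key step and equal to it in regiocontrol. In step economy it is worse, roughly nine operations to 9 against three. It is the better choice on one point: no electrophilic halogenation is run beside the prenyl alkene, and it would suit congeners with a free 2'-hydroxyl.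

Alternative 2: The cut is C4a–C5 of ring A. Forward, base would convert the 3,5,7-triketo ester A4 (methyl 7-[(4R)-4-Ar-2,2-dimethyl-1,3-dioxolan-4-yl]-3,5,7-trioxoheptanoate) into the acylphloroglucinol A5 ([(4R)-4-Ar-2,2-dimethyl-1,3-dioxolan-4-yl](2,4,6-trihydroxyphenyl)methanone) by Claisen condensation of the methylene next to the future C4 carbonyl onto the ester carbon.
- In its favour: it follows the biosynthetic folding, and the hindered ketone next to the quaternary carbon disfavours the competing aldol mode. Ring A appears with free phenols, so no aryl ether is cleaved with acid beside the prenyl group; on this point it is better than the chosen plan. Claisen cyclisations of this polyketide kind are known, which the chosen key step is not.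
- Against it here: A4 must be assembled by acylating a polyanion of a 3,5-dioxo ester with a hindered, α-oxygenated acyl donor whose stereocentre still has to be made by the same epoxidation chemistry. The triketo ester can lactonise to a pyrone or fragment by retro-Claisen reaction. The step closes ring A only, so A5 still needs acetonide removal and a selective O-alkylation to close ring C.
- Comparison: structurally it forms one ring and one bond against two rings and three bonds. Mechanistically it is known in kind but delicate in regiochemistry, so it is equal or slightly better in certainty. In step economy it is no shorter and probably longer.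

Alternative 3: The cut is C3–C4. Forward, a chiral triazolium-derived carbene would add to the aldehyde of the keto aldehyde A6 (2-(2-Ar-2-oxoethoxy)-4,6-bis(methoxymethoxy)benzaldehyde), and the Breslow intermediate would attack the tethered aryl ketone. This closes ring C and creates C3 in A7 ((3R)-3-Ar-3-hydroxy-5,7-bis(methoxymethoxy)chroman-4-one).
- In its favour: the enantioselective intramolecular aldehyde–ketone benzoin reaction to 3-hydroxychroman-4-ones is an established reaction type. A6 comes from one O-alkylation of a ring A salicylaldehyde with a ring B α-halo ketone. The whole route would take about six steps from 1. On precedent and on step economy it is clearly better than the chosen plan.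
- Against it here: the ketone is electron-rich and flanked by an ortho methoxy group, and the aldehyde sits between two oxygen substituents on an electron-rich ring, so both partners are sluggish. The configuration of C3 would depend entirely on an untested catalyst–substrate match. The benzoin step is reversible, so selectivity could erode. The final removal of the methoxymethyl groups needs acid beside the prenyl group, which is equal to the last step of the chosen plan.
- Comparison: structurally it forms one ring and one bond and makes ring formation and stereocontrol the same event, whereas the chosen plan sets C3 early by reagent control and forms no stereocentre in the ring-forming step. The chosen plan builds ring A with its oxygenation from non-aromatic pieces, at the price of an unprecedented step and a longer route. Alternative 3 therefore serves as the fallback for the key step.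

Key step: step 13

Remarks on the chemistry, before the steps:
- Ar = 2,4-dimethoxy-3-(3-methylbut-2-en-1-yl)phenyl throughout.
- The cycloaddition precursor carries its C3 oxygen as a triethylsilyl ether, not as a free hydroxyl. A free tertiary hydroxyl next to the alkoxy ynone invites 5-endo cyclisation to a 3(2H)-furanone and α-ketol shift.
- The ethynyl ether is kept masked as its dichlorovinyl ether until the aldehyde has been consumed.
- Assumption: tert-butoxyacetylene is made (steps 9 and 10) and not bought; tert-butyl vinyl ether is taken as the commercial starting material for it. This building block is needed in several equivalents, and the vinyl ether route makes it without dichloroacetylene, which is therefore generated only once, in the flask and on the scale of step 5.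
- The spatial arrangement at the quaternary carbon is the same from 10 to 28. Its CIP letter changes (R in 10, S in 13 and 14, R from 15 on) only because the ranks of the two oxygenated arms change.

## Steps

Step 1
Reactants: 1 1,3-dimethoxybenzene; 2 1-bromo-3-methylbut-2-ene (prenyl bromide)
Product: 4 1,3-dimethoxy-2-(3-methylbut-2-en-1-yl)benzene, via 2,6-dimethoxyphenyllithium 3 (not isolated)
Conditions: n-BuLi (1.1 equiv), THF, 0 °C→rt; then 2, −78 °C→rt
Reagents that add atoms: none
Why: Directed ortho-metalation; both methoxy groups acidify and coordinate C2, and the aryllithium displaces the primary allylic bromide by SN2.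

Step 2
Reactants: 4 1,3-dimethoxy-2-(3-methylbut-2-en-1-yl)benzene
Product: 5 1-bromo-2,4-dimethoxy-3-(3-methylbut-2-en-1-yl)benzene (ArBr)
Conditions: NBS (1.0 equiv), MeCN, −10→0 °C, dark
Reagents that add atoms: N-bromosuccinimide, O=C1CCC(=O)N1Br
Why: Electrophilic aromatic bromination; the position ortho and para to the two methoxy groups should react with NBS in dry acetonitrile much faster than the trisubstituted alkene, which needs a nucleophile or a radical chain to consume bromine. One equivalent and the equivalence of the two activated positions should give a single monobromide.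

Step 3
Reactants: 5 ArBr; 6 2-bromoprop-2-en-1-ol
Product: 9 2-Ar-prop-2-en-1-ol, via aryllithium ArLi 7 (not isolated), via lithium aryltriisopropoxyborate 8 (not isolated)
Conditions: n-BuLi, THF, −78 °C; B(OiPr)3, −78 °C→rt; then 6, Pd(OAc)2 (2 mol %), SPhos (4 mol %), aq K3PO4, 40 °C
Reagents that add atoms: none
Why: Bromine–lithium exchange, borylation and Suzuki–Miyaura coupling in one flask; vinyl bromides couple readily and the free hydroxyl is tolerated. Exchange at −78 °C is far faster than deprotonation of the prenyl methylene.

Step 4
Reactants: 9 2-Ar-prop-2-en-1-ol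
Product: 10 [(2R)-2-Ar-oxiran-2-yl]methanol
Conditions: Ti(OiPr)4 (10 mol %), D-(−)-diisopropyl tartrate (12 mol %), t-BuOOH (2 equiv, isooctane), 4 Å MS, CH2Cl2, −25 °C; NaOH–brine work-up
Reagents that add atoms: tert-butyl hydroperoxide, CC(C)(C)OO
Why: Sharpless asymmetric epoxidation; the allylic hydroxyl binds titanium, so only the 1,1-disubstituted alkene should be epoxidised and the prenyl alkene left alone. The D-(−)-tartrate should deliver oxygen to the face that gives the (R)-epoxy alcohol (the L-(+) ester gives the (S) series from 2-substituted allyl alcohols). The catalytic, sieve-dried protocol and a non-acidic work-up limit Lewis-acid opening of the electron-rich benzylic epoxide.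

Step 5
Reactants: 10 [(2R)-2-Ar-oxiran-2-yl]methanol; 11 trichloroethylene
Product: 13 (2S)-2-Ar-2-{[(E)-1,2-dichloroethenyl]oxymethyl}oxirane, via dichloroacetylene 12 (not isolated)
Conditions: KH (1.5 equiv), THF, 0 °C; then 11 (1.1 equiv), −78 °C→rt
Reagents that add atoms: none
Why: Anti addition of the alkoxide to dichloroacetylene generated in the flask from trichloroethylene should give the (E)-1,2-dichlorovinyl ether; the toxic alkyne is never isolated. A Payne rearrangement of the epoxy alkoxide is degenerate and returns the same enantiomer, so the stereocentre is not at risk.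

Step 6
Reactants: 13 (2S)-2-Ar-2-{[(E)-1,2-dichloroethenyl]oxymethyl}oxirane
Product: 14 (2S)-2-Ar-3-{[(E)-1,2-dichloroethenyl]oxy}propane-1,2-diol
Conditions: KOH (5 equiv), DMSO–H2O (5:1), 50 °C
Reagents that add atoms: water, O (delivered as hydroxide)
Why: SN2 opening of the 2,2-disubstituted oxirane by hydroxide at the unhindered methylene; the C–O bond at the quaternary carbon is not broken, so the configuration is retained. The chlorinated vinyl ether is expected to tolerate aqueous base at this temperature.

Step 7
Reactants: 14 (2S)-2-Ar-3-{[(E)-1,2-dichloroethenyl]oxy}propane-1,2-diol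
Product: 15 (2R)-2-Ar-3-{[(E)-1,2-dichloroethenyl]oxy}-1,2-bis(triethylsilyloxy)propane
Conditions: Et3SiOTf (2.5 equiv), 2,6-lutidine (4 equiv), CH2Cl2, −78→0 °C
Reagents that add atoms: triethylsilyl trifluoromethanesulfonate, CC[Si](CC)(CC)OS(=O)(=O)C(F)(F)F
Why: The silyl triflate silylates both the hindered tertiary and the primary hydroxyl. Protecting the tertiary oxygen blocks the α-ketol shift of the later aldehyde and furanone formation from the later ynone.

Step 8
Reactants: 15 (2R)-2-Ar-3-{[(E)-1,2-dichloroethenyl]oxy}-1,2-bis(triethylsilyloxy)propane
Product: 16 (2R)-2-Ar-3-{[(E)-1,2-dichloroethenyl]oxy}-2-(triethylsilyloxy)propanal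
Conditions: (COCl)2 (4 equiv), DMSO (8 equiv), CH2Cl2, −78→−35 °C; Et3N, −78→0 °C
Reagents that add atoms: none
Why: Swern conditions cleave and oxidise primary triethylsilyl ethers directly to aldehydes, while the tertiary silyl ether cannot react. The α-carbon is quaternary, so the aldehyde cannot epimerise.

Step 9
Reactants: 17 tert-butyl vinyl ether
Product: 19 (Z)-1-bromo-2-tert-butoxyethene, via 1,2-dibromo-1-tert-butoxyethane 18 (not isolated)
Conditions: Br2 (1.0 equiv), pentane, −78 °C; then Et3N (1.5 equiv), −78 °C→gentle reflux; filtered, distilled at reduced pressure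
Reagents that add atoms: bromine, BrBr
Why: Electrophilic addition of bromine to the enol ether, then amine-induced dehydrobromination of the α,β-dibromo ether, which ionises readily at the oxygen-bearing carbon and loses the acidified β-proton; this is the classical entry to β-halovinyl ethers. The (Z) isomer is expected to predominate, and either isomer is converted in step 10. Low temperature and the amine keep the acid-labile tert-butyl ether intact.

Step 10
Reactants: 19 (Z)-1-bromo-2-tert-butoxyethene
Product: 21 tert-butoxyacetylene, via sodium tert-butoxyacetylide 20 (not isolated)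
Conditions: NaNH2 (2.5 equiv), liq. NH3, −40 °C; then pentane, cold brine, −20 °C; distilled below 30 °C at reduced pressure
Reagents that add atoms: none
Why: Anti elimination of HBr from the β-bromovinyl ether by amide gives the alkoxyacetylene, which a second equivalent of amide holds as the sodium acetylide until the aqueous quench; this is the classical sodium amide route to alkoxyacetylenes. The product is kept cold because tert-butyl ynol ethers lose 2-methylpropene by retro-ene reaction on warming.

Step 11
Reactants: 16 (2R)-2-Ar-3-{[(E)-1,2-dichloroethenyl]oxy}-2-(triethylsilyloxy)propanal; 21 tert-butoxyacetylene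
Product: 25 (2R,3RS)-2-Ar-5-tert-butoxy-1-(ethynyloxy)-2-(triethylsilyloxy)pent-4-yn-3-ol, via lithium tert-butoxyacetylide 22 (not isolated), via lithium dichlorovinyl carbinolate 23 (not isolated), via dilithiated ethynyl ether carbinolate 24 (not isolated)
Conditions: 21 (1.5 equiv), n-BuLi (1.4 equiv), THF, −78 °C; 16, −78 °C; then n-BuLi (2.4 equiv), −78 °C; MeOH then pH 7 buffer, −78 °C
Reagents that add atoms: none
Why: 1,2-Addition of the lithium alkoxyacetylide to the non-enolisable aldehyde, then dehydrochlorination and chlorine–lithium exchange of the dichlorovinyl ether in the same flask once no carbonyl is left. The carbinol centre forms as a mixture that step 12 removes. Low temperature and a neutral quench are meant to prevent silyl migration and Meyer–Schuster rearrangement.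

Step 12
Reactants: 25 (2R,3RS)-2-Ar-5-tert-butoxy-1-(ethynyloxy)-2-(triethylsilyloxy)pent-4-yn-3-ol
Product: 26 (2R)-2-Ar-5-tert-butoxy-1-(ethynyloxy)-2-(triethylsilyloxy)pent-4-yn-3-one
Conditions: activated MnO2 (20 equiv), CH2Cl2, rt
Reagents that add atoms: none
Why: Neutral heterogeneous oxidation of a propargylic alcohol; the acid-free conditions should spare both ynol ethers, the silyl ether and the prenyl group.

Step 13
Reactants: 26 (2R)-2-Ar-5-tert-butoxy-1-(ethynyloxy)-2-(triethylsilyloxy)pent-4-yn-3-one; 21 tert-butoxyacetylene
Product: 27 (3R)-3-Ar-5,7-di-tert-butoxy-3-(triethylsilyloxy)-2,3-dihydro-4H-chromen-4-one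
Conditions: [Rh(cod)2]BF4 (5 mol %), rac-BINAP (5 mol %), H2 then Ar, CH2Cl2, rt; 26 added over 2 h to 21 (3 equiv)
Reagents that add atoms: none
Why: Proposed new method: the cationic monovalent rhodium–bisphosphine fragment freed by hydrogenating the cod ligands should bind the electron-poor ynone and the electron-rich ethynyl ether of 26 and couple them oxidatively to a rhodacyclopentadiene, forming C4a–C8a; this closes ring C as the six-membered ring defined by the four-atom O1–C2–C3–C4 tether (a 1,7-diyne cyclisation). Insertion of 21 into the rhodacycle and reductive elimination should then form C5–C6 and C7–C8 and close ring A directly as the benzene ring. The closest known reaction type is the rhodium-catalysed [2+2+2] cycloaddition of tethered diynes with monoalkynes, which tolerates alkynyl ethers and carbonyl-substituted alkynes; the combination of an acyl ynol ether, an ethynyl ether and a third ynol ether has no direct precedent. No stereocentre is created, and C3 lies in the tether, bears no hydrogen and is silyl-protected, so it should pass through unchanged. Two selectivities are needed. Cross- over homo-trimerisation should be secured by the tether, which makes 26 a chelating diyne, and by adding 26 slowly to an excess of 21. The orientation of 21 with its oxygen on C7 should be secured by polarity matching (its nucleophilic CH carbon bonds to the electrophilic, oxygen-bearing C5 and its oxygen-bearing carbon to the nucleophilic C8) and by the two tert-butoxy groups avoiding an ortho relationship. Room temperature keeps the tert-butyl ynol ethers from losing 2-methylpropene by retro-ene reaction.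

Step 14
Reactants: 27 (3R)-3-Ar-5,7-di-tert-butoxy-3-(triethylsilyloxy)-2,3-dihydro-4H-chromen-4-one
Product: 28 (3R)-3-Ar-3,5,7-trihydroxy-2,3-dihydro-4H-chromen-4-one (target)
Conditions: CF3CO2H (15 vol %), H2O (2 vol %), CH2Cl2, 0 °C
Reagents that add atoms: none
Why: Acidolysis of the two aryl tert-butyl ethers (loss of 2-methylpropene from the tert-butyl cation, with water as a trap) and protodesilylation of the triethylsilyl ether. The ethers of the acylphloroglucinol are good leaving groups and should cleave under conditions too mild to protonate the prenyl alkene at a useful rate. The C3 carbinol is next to the carbonyl and should not ionise.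

## Compound list

1 | 1,3-dimethoxybenzene | COc1cccc(OC)c1 | starting material
2 | 1-bromo-3-methylbut-2-ene (prenyl bromide) | CC(C)=CCBr | starting material
3 | 2,6-dimethoxyphenyllithium | [Li]c1c(OC)cccc1OC | intermediate
4 | 1,3-dimethoxy-2-(3-methylbut-2-en-1-yl)benzene | COc1cccc(OC)c1CC=C(C)C | intermediate
5 | 1-bromo-2,4-dimethoxy-3-(3-methylbut-2-en-1-yl)benzene | COc1ccc(Br)c(OC)c1CC=C(C)C | intermediate
6 | 2-bromoprop-2-en-1-ol | OCC(Br)=C | starting material
7 | [2,4-dimethoxy-3-(3-methylbut-2-en-1-yl)phenyl]lithium | COc1ccc([Li])c(OC)c1CC=C(C)C | intermediate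
8 | lithium [2,4-dimethoxy-3-(3-methylbut-2-en-1-yl)phenyl]triisopropoxyborate | [Li+].COc1ccc([B-](OC(C)C)(OC(C)C)OC(C)C)c(OC)c1CC=C(C)C | intermediate
9 | 2-[2,4-dimethoxy-3-(3-methylbut-2-en-1-yl)phenyl]prop-2-en-1-ol | COc1ccc(C(=C)CO)c(OC)c1CC=C(C)C | intermediate
10 | [(2R)-2-[2,4-dimethoxy-3-(3-methylbut-2-en-1-yl)phenyl]oxiran-2-yl]methanol | COc1ccc([C@@]2(CO)CO2)c(OC)c1CC=C(C)C | intermediate
11 | trichloroethylene | ClC=C(Cl)Cl | starting material
12 | dichloroacetylene | ClC#CCl | intermediate
13 | (2S)-2-{[(E)-1,2-dichloroethenyl]oxymethyl}-2-[2,4-dimethoxy-3-(3-methylbut-2-en-1-yl)phenyl]oxirane | COc1ccc([C@@]2(CO/C(Cl)=C\Cl)CO2)c(OC)c1CC=C(C)C | intermediate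
14 | (2S)-3-{[(E)-1,2-dichloroethenyl]oxy}-2-[2,4-dimethoxy-3-(3-methylbut-2-en-1-yl)phenyl]propane-1,2-diol | COc1ccc([C@](O)(CO)CO/C(Cl)=C\Cl)c(OC)c1CC=C(C)C | intermediate
15 | (2R)-3-{[(E)-1,2-dichloroethenyl]oxy}-2-[2,4-dimethoxy-3-(3-methylbut-2-en-1-yl)phenyl]-1,2-bis(triethylsilyloxy)propane | COc1ccc([C@](O[Si](CC)(CC)CC)(CO[Si](CC)(CC)CC)CO/C(Cl)=C\Cl)c(OC)c1CC=C(C)C | intermediate
16 | (2R)-3-{[(E)-1,2-dichloroethenyl]oxy}-2-[2,4-dimethoxy-3-(3-methylbut-2-en-1-yl)phenyl]-2-(triethylsilyloxy)propanal | COc1ccc([C@](O[Si](CC)(CC)CC)(C=O)CO/C(Cl)=C\Cl)c(OC)c1CC=C(C)C | intermediate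
17 | tert-butyl vinyl ether | C=COC(C)(C)C | starting material
18 | 1,2-dibromo-1-tert-butoxyethane (racemic) | BrCC(Br)OC(C)(C)C | intermediate
19 | (Z)-1-bromo-2-tert-butoxyethene | Br/C=C\OC(C)(C)C | intermediate
20 | sodium tert-butoxyacetylide | [Na+].[C-]#COC(C)(C)C | intermediate
21 | tert-butoxyacetylene | C#COC(C)(C)C | intermediate
22 | lithium tert-butoxyacetylide | [Li]C#COC(C)(C)C | intermediate
23 | lithium (2R,3RS)-5-tert-butoxy-1-{[(E)-1,2-dichloroethenyl]oxy}-2-[2,4-dimethoxy-3-(3-methylbut-2-en-1-yl)phenyl]-2-(triethylsilyloxy)pent-4-yn-3-olate | [Li+].COc1ccc([C@](O[Si](CC)(CC)CC)(C([O-])C#COC(C)(C)C)CO/C(Cl)=C\Cl)c(OC)c1CC=C(C)C | intermediate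
24 | lithium (2R,3RS)-5-tert-butoxy-2-[2,4-dimethoxy-3-(3-methylbut-2-en-1-yl)phenyl]-1-(lithioethynyloxy)-2-(triethylsilyloxy)pent-4-yn-3-olate | [Li+].COc1ccc([C@](O[Si](CC)(CC)CC)(C([O-])C#COC(C)(C)C)COC#C[Li])c(OC)c1CC=C(C)C | intermediate
25 | (2R,3RS)-5-tert-butoxy-2-[2,4-dimethoxy-3-(3-methylbut-2-en-1-yl)phenyl]-1-(ethynyloxy)-2-(triethylsilyloxy)pent-4-yn-3-ol | COc1ccc([C@](O[Si](CC)(CC)CC)(C(O)C#COC(C)(C)C)COC#C)c(OC)c1CC=C(C)C | intermediate
26 | (2R)-5-tert-butoxy-2-[2,4-dimethoxy-3-(3-methylbut-2-en-1-yl)phenyl]-1-(ethynyloxy)-2-(triethylsilyloxy)pent-4-yn-3-one | COc1ccc([C@](O[Si](CC)(CC)CC)(C(=O)C#COC(C)(C)C)COC#C)c(OC)c1CC=C(C)C | intermediate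
27 | (3R)-5,7-di-tert-butoxy-3-[2,4-dimethoxy-3-(3-methylbut-2-en-1-yl)phenyl]-3-(triethylsilyloxy)-2,3-dihydro-4H-chromen-4-one | COc1ccc([C@@]2(O[Si](CC)(CC)CC)COc3cc(OC(C)(C)C)cc(OC(C)(C)C)c3C2=O)c(OC)c1CC=C(C)C | intermediate
28 | (3R)-3,5,7-trihydroxy-3-[2,4-dimethoxy-3-(3-methylbut-2-en-1-yl)phenyl]-2,3-dihydro-4H-chromen-4-one | COc1ccc([C@@]2(O)COc3cc(O)cc(O)c3C2=O)c(OC)c1CC=C(C)C | target

## Step count and least certain steps

Total: 14 steps. Longest linear sequence: 12 steps (steps 1–8 and 11–14, from 1,3-dimethoxybenzene). Steps 9 and 10 are the two-step branch to 21.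

Step 13 (key step). The most likely failure is that 21 homotrimerises or oligomerises, or that the terminal ynol ethers divert the catalyst into vinylidene- or ketene-type species, before the hindered push–pull ynone engages. The second is insertion of 21 in the reverse sense, since the polarity argument is untested on a rhodacycle. The fallback uses known chemistry, sets out from 5 and returns at 28.
- Bromine–lithium exchange of 5 (through 7) and acylation with 2-chloro-N-methoxy-N-methylacetamide would give 2-chloro-1-Ar-ethanone F1.
- 2,4,6-Trihydroxybenzaldehyde and chloromethyl methyl ether would give 2-hydroxy-4,6-bis(methoxymethoxy)benzaldehyde F2, the chelated ortho hydroxyl staying free.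
- O-Alkylation of F2 with F1 (K2CO3, NaI, acetone) would give the keto aldehyde 2-(2-Ar-2-oxoethoxy)-4,6-bis(methoxymethoxy)benzaldehyde F3, the compound called A6 above.
- An aminoindanol-derived chiral triazolium salt with an amine base would close ring C by intramolecular crossed benzoin reaction to (3R)-3-Ar-3-hydroxy-5,7-bis(methoxymethoxy)chroman-4-one F4, identical with A7.
- Dilute HCl in methanol would remove the methoxymethyl groups and give 28.

Step 4. The most likely failure is titanium-promoted ionisation of the product epoxide at its electron-rich benzylic carbon during reaction or work-up (opening by isopropanol or tartrate, or Meinwald rearrangement), with loss of material and of enantiomeric purity. The fallback sets out from 9 and returns at 10. Oxidation of 9 with MnO2 would give 2-Ar-prop-2-enal F5. Iminium-catalysed nucleophilic epoxidation with aqueous H2O2 and a cinchona-derived primary amine salt, with no Lewis acid present, would give (2S)-2-Ar-oxirane-2-carbaldehyde F6, whose formyl group disfavours ionisation. NaBH4 reduction would then give 10.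

Step 6. The most likely failure is competing ionisation at the quaternary benzylic carbon in the aqueous medium, where attack by water inverts or scrambles C3 and lowers the enantiomeric purity. Base-induced dehydrochlorination of the dichlorovinyl ether is a second possibility. The fallback sets out from 13 and returns at 16.
- Sodium benzenethiolate in THF–ethanol at room temperature, a soft nucleophile in a basic and far less ionising medium, would open 13 at the methylene to (2R)-2-Ar-1-{[(E)-1,2-dichloroethenyl]oxy}-3-(phenylsulfanyl)propan-2-ol F7.
- Et3SiOTf and 2,6-lutidine would give its triethylsilyl ether F8.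
- NaIO4 would give the sulfoxide F9.
- Pummerer rearrangement of F9 with trifluoroacetic anhydride and 2,6-lutidine, followed by hydrolysis with aqueous NaHCO3, would give 16.

Step 9. The most likely failure is loss of the tert-butyl group from the α-bromo ether 18 (fragmentation toward bromoacetaldehyde) before the amine induces elimination, or quaternisation of the amine without subsequent elimination. The fallback sets out from 11 and returns at 21, bypassing steps 9 and 10. Potassium tert-butoxide and 11 in THF (−78 °C→rt) would give tert-butyl (E)-1,2-dichloroethenyl ether F10 by addition of the alkoxide to 12 formed in the flask. n-BuLi (2.1 equiv) at −78 °C and a cold water quench would then give 21 by way of 22. The price is a second in-flask generation of 12, on a larger scale.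

Step 11. The most likely failure is migration of the triethylsilyl group from the tertiary oxygen to the neighbouring lithium alkoxide, or acid-induced Meyer–Schuster-type rearrangement of the alkoxyethynyl carbinol on work-up. The fallback sets out from 16 and returns at 26, so it also bypasses the oxidation of step 12. Pinnick oxidation (NaClO2, NaH2PO4, 2-methyl-2-butene) would give (2R)-2-Ar-3-{[(E)-1,2-dichloroethenyl]oxy}-2-(triethylsilyloxy)propanoic acid F11. Coupling with N,O-dimethylhydroxylamine would give the N-methoxy-N-methyl amide F12. Addition of 22 and then n-BuLi at −78 °C, which converts the dichlorovinyl ether while the carbonyl is masked as the chelated tetrahedral adduct, would give 26 on quench, with no free carbinol.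

Step 14. The most likely failure is Markovnikov addition of acid or water to the prenyl alkene, or tert-butylation of ring A by the released cation, if the ether cleavage needs stronger acid than planned. The fallback sets out from 27 and returns at 28. Me3SiOTf and 2,6-lutidine in CH2Cl2 at 0 °C would exchange the two tert-butyl ethers for trimethylsilyl ethers without free protic acid, giving (3R)-3-Ar-3-(triethylsilyloxy)-5,7-bis(trimethylsilyloxy)-2,3-dihydro-4H-chromen-4-one F13. Bu4NF buffered with acetic acid would then remove all three silyl groups to give 28.

## Further compounds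

F1 | step 13 | 2-chloro-1-[2,4-dimethoxy-3-(3-methylbut-2-en-1-yl)phenyl]ethanone | COc1ccc(C(=O)CCl)c(OC)c1CC=C(C)C
F2 | step 13 | 2-hydroxy-4,6-bis(methoxymethoxy)benzaldehyde | O=Cc1c(O)cc(OCOC)cc1OCOC
F3 | step 13 | 2-{2-[2,4-dimethoxy-3-(3-methylbut-2-en-1-yl)phenyl]-2-oxoethoxy}-4,6-bis(methoxymethoxy)benzaldehyde | O=Cc1c(OCC(=O)c2ccc(OC)c(CC=C(C)C)c2OC)cc(OCOC)cc1OCOC
F4 | step 13 | (3R)-3-[2,4-dimethoxy-3-(3-methylbut-2-en-1-yl)phenyl]-3-hydroxy-5,7-bis(methoxymethoxy)-2,3-dihydro-4H-chromen-4-one | COc1ccc([C@@]2(O)COc3cc(OCOC)cc(OCOC)c3C2=O)c(OC)c1CC=C(C)C
F5 | step 4 | 2-[2,4-dimethoxy-3-(3-methylbut-2-en-1-yl)phenyl]prop-2-enal | COc1ccc(C(=C)C=O)c(OC)c1CC=C(C)C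
F6 | step 4 | (2S)-2-[2,4-dimethoxy-3-(3-methylbut-2-en-1-yl)phenyl]oxirane-2-carbaldehyde | COc1ccc([C@@]2(C=O)CO2)c(OC)c1CC=C(C)C
F7 | step 6 | (2R)-1-{[(E)-1,2-dichloroethenyl]oxy}-2-[2,4-dimethoxy-3-(3-methylbut-2-en-1-yl)phenyl]-3-(phenylsulfanyl)propan-2-ol | COc1ccc([C@](O)(CSc2ccccc2)CO/C(Cl)=C\Cl)c(OC)c1CC=C(C)C
F8 | step 6 | triethylsilyl ether of F7, (2R) | COc1ccc([C@](O[Si](CC)(CC)CC)(CSc2ccccc2)CO/C(Cl)=C\Cl)c(OC)c1CC=C(C)C
F9 | step 6 | sulfoxide of F8, (2R), mixture at sulfur | COc1ccc([C@](O[Si](CC)(CC)CC)(CS(=O)c2ccccc2)CO/C(Cl)=C\Cl)c(OC)c1CC=C(C)C
F10 | step 9 | tert-butyl (E)-1,2-dichloroethenyl ether | CC(C)(C)O/C(Cl)=C\Cl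
F11 | step 11 | (2R)-3-{[(E)-1,2-dichloroethenyl]oxy}-2-[2,4-dimethoxy-3-(3-methylbut-2-en-1-yl)phenyl]-2-(triethylsilyloxy)propanoic acid | COc1ccc([C@](O[Si](CC)(CC)CC)(C(=O)O)CO/C(Cl)=C\Cl)c(OC)c1CC=C(C)C
F12 | step 11 | (2R)-3-{[(E)-1,2-dichloroethenyl]oxy}-2-[2,4-dimethoxy-3-(3-methylbut-2-en-1-yl)phenyl]-N-methoxy-N-methyl-2-(triethylsilyloxy)propanamide | COc1ccc([C@](O[Si](CC)(CC)CC)(C(=O)N(C)OC)CO/C(Cl)=C\Cl)c(OC)c1CC=C(C)C
F13 | step 14 | (3R)-3-[2,4-dimethoxy-3-(3-methylbut-2-en-1-yl)phenyl]-3-(triethylsilyloxy)-5,7-bis(trimethylsilyloxy)-2,3-dihydro-4H-chromen-4-one | COc1ccc([C@@]2(O[Si](CC)(CC)CC)COc3cc(O[Si](C)(C)C)cc(O[Si](C)(C)C)c3C2=O)c(OC)c1CC=C(C)C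
A1 | alternative 1 | 1,3-dimethoxy-2-(3-methylbut-2-en-1-yl)-1-(trimethylsilyloxy)buta-1,3-diene | COC(O[Si](C)(C)C)=C(CC=C(C)C)C(OC)=C
A2 | alternative 1 | 1-(tert-butyldimethylsilyloxy)but-3-yn-2-one | C#CC(=O)CO[Si](C)(C)C(C)(C)C
A3 | alternative 1 | 2-(tert-butyldimethylsilyloxy)-1-[2-hydroxy-4-methoxy-3-(3-methylbut-2-en-1-yl)phenyl]ethanone | COc1ccc(C(=O)CO[Si](C)(C)C(C)(C)C)c(O)c1CC=C(C)C
A4 | alternative 2 | methyl 7-[(4R)-4-[2,4-dimethoxy-3-(3-methylbut-2-en-1-yl)phenyl]-2,2-dimethyl-1,3-dioxolan-4-yl]-3,5,7-trioxoheptanoate | COc1ccc([C@]2(C(=O)CC(=O)CC(=O)CC(=O)OC)COC(C)(C)O2)c(OC)c1CC=C(C)C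
A5 | alternative 2 | [(4R)-4-[2,4-dimethoxy-3-(3-methylbut-2-en-1-yl)phenyl]-2,2-dimethyl-1,3-dioxolan-4-yl](2,4,6-trihydroxyphenyl)methanone | COc1ccc([C@]2(C(=O)c3c(O)cc(O)cc3O)COC(C)(C)O2)c(OC)c1CC=C(C)C
A6 | alternative 3 | 2-{2-[2,4-dimethoxy-3-(3-methylbut-2-en-1-yl)phenyl]-2-oxoethoxy}-4,6-bis(methoxymethoxy)benzaldehyde | O=Cc1c(OCC(=O)c2ccc(OC)c(CC=C(C)C)c2OC)cc(OCOC)cc1OCOC
A7 | alternative 3 | (3R)-3-[2,4-dimethoxy-3-(3-methylbut-2-en-1-yl)phenyl]-3-hydroxy-5,7-bis(methoxymethoxy)-2,3-dihydro-4H-chromen-4-one | COc1ccc([C@@]2(O)COc3cc(OCOC)cc(OCOC)c3C2=O)c(OC)c1CC=C(C)C
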